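**Plan**

- Cuts, in retrosynthetic order: (i) the aryl C–CH2 bond of the methylene bridge; (ii) the C4–geranyl bond of the dearomatised ring; (iii) the aryl–prenyl, aryl–butanoyl and two aryl–methyl bonds of two simple phloroglucinols.
- Enabling feature: the bridge CH2 sits on C6 of an enolised cyclohexane-1,3,5-trione ring (between C1=O and C5–OH). It can therefore be carried as a C6-methyl group and unveiled by two-electron oxidation as an exocyclic methylene trione (quinone-methide type). The arene half has exactly one free ring CH (C5, between two OH) to attack it.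
- The same methyl makes the precursor 3,5-dimethylphloroacetophenone C2v-symmetric, so its two methyl-bearing ring carbons are homotopic. A Pd-catalysed asymmetric dearomative geranylation picks one face of either carbon and sets the only stereocentre (quaternary C4, R). No later step can touch it.
- Forward: phloroglucinol → butanoyl → prenyl (arene half); phloroacetophenone → dimethyl → geranyl (dearomatised half). No ring is built; both six-membered rings are bought as phloroglucinols.
- The halves are joined last, without protecting groups, by a TEMPO-mediated anodic dehydrogenative coupling whose only by-product is H2.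

Key step: step 6

Assumption 1: the sense of induction of the Trost-ligand catalyst in step 5 cannot be fixed in advance; the ligand enantiomer that delivers (4R)-9 is the one to be used.
Assumption 2: the β-triketone rings are drawn in the tautomeric form of the target SMILES, and all R/S letters refer to the tautomer drawn.

**Step 1**
Reactants: 1 phloroglucinol (benzene-1,3,5-triol)
Product: 2 1-(2,4,6-trihydroxyphenyl)butan-1-one
Conditions: butanoyl chloride (1.0 equiv), AlCl3 (3 equiv), PhNO2/CH2Cl2, 0 °C → 60 °C; aq. HCl work-up
Reagents that add atoms: butanoyl chloride, CCCC(Cl)=O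
Why: Friedel–Crafts C-acylation of the very electron-rich triol stops at the mono-ketone because the chelated aryl ketone product is deactivated.

**Step 2**
Reactants: 2 1-(2,4,6-trihydroxyphenyl)butan-1-one
Product: 3 1-[2,4,6-trihydroxy-3-(3-methylbut-2-en-1-yl)phenyl]butan-1-one
Conditions: prenyl bromide (0.9 equiv), 10% aq. KOH, 0 °C; then 1 M HCl to pH 4, chromatography
Reagents that add atoms: prenyl bromide, CC(C)=CCBr
Why: C-alkylation of the ambident phloroglucinol phenolate in water (O-solvation favours C-attack) with a deficit of bromide should give the mono-C-prenyl compound as one regioisomer, since the two free ring carbons are equivalent.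

**Step 3**
Reactants: 4 1-(2,4,6-trihydroxyphenyl)ethan-1-one (phloroacetophenone)
Product: 6 1-(2,4,6-trihydroxy-3,5-dimethylphenyl)ethan-1-one, via 3-methylphloroacetophenone 5 (not isolated)
Conditions: NaOMe (3 equiv), MeI (2.2 equiv), MeOH, 0 °C → rt; then 1 M HCl, chromatography
Reagents that add atoms: iodomethane, CI
Why: twofold C-methylation of the phloroglucinol phenolate at its two free ring carbons, a standard nuclear methylation of acylphloroglucinols, with the MeI charge limited to hold back gem-dimethylation.

**Step 4**
Reactants: 7 geraniol [(2E)-3,7-dimethylocta-2,6-dien-1-ol]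
Product: 8 (2E)-3,7-dimethylocta-2,6-dien-1-yl methyl carbonate
Conditions: ClCO2Me (1.3 equiv), pyridine (2 equiv), CH2Cl2, 0 °C → rt
Reagents that add atoms: methyl chloroformate, COC(=O)Cl
Why: O-acylation of the primary allylic alcohol gives the carbonate without touching the alkene geometry and supplies the ionisable leaving group (and internal methoxide base) for the Tsuji–Trost step.

**Step 5**
Reactants: 6 1-(2,4,6-trihydroxy-3,5-dimethylphenyl)ethan-1-one; 8 (2E)-3,7-dimethylocta-2,6-dien-1-yl methyl carbonate
Product: 9 (4R)-2-acetyl-4-[(2E)-3,7-dimethylocta-2,6-dien-1-yl]-3,5-dihydroxy-4,6-dimethylcyclohexa-2,5-dien-1-one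
Conditions: Pd2(dba)3·CHCl3 (2.5 mol %), DACH-phenyl Trost ligand (7.5 mol %, enantiomer chosen for the configuration of 9), 8 (1.0 equiv), THF, 0 °C → rt
Reagents that add atoms: none
Why: Pd-catalysed asymmetric allylic alkylation (Tsuji–Trost) run as a catalytic asymmetric dearomatisation, in which the phenolate of C2v-symmetric 6 attacks the unsubstituted terminus of the (E)-geranyl π-allyl-Pd complex through one of its two homotopic methyl-bearing ring carbons, the chiral ligand pocket choosing the face of that carbon and so setting the quaternary (R) centre, while reversible O-allylation under Pd and the methyl groups on both non-acylated ring carbons leave the dearomatised mono-C-geranyl product as the only sink.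

**Step 6**
Reactants: 9 (4R)-2-acetyl-4-[(2E)-3,7-dimethylocta-2,6-dien-1-yl]-3,5-dihydroxy-4,6-dimethylcyclohexa-2,5-dien-1-one; 3 1-[2,4,6-trihydroxy-3-(3-methylbut-2-en-1-yl)phenyl]butan-1-one
Product: 12 (4R)-2-acetyl-6-{[3-butanoyl-2,4,6-trihydroxy-5-(3-methylbut-2-en-1-yl)phenyl]methyl}-4-[(2E)-3,7-dimethylocta-2,6-dien-1-yl]-3,5-dihydroxy-4-methylcyclohexa-2,5-dien-1-one, via TEMPO alkoxyamine 10 (not isolated), via methylene trione 11 (not isolated)
Conditions: undivided cell, graphite felt (+) | Pt (−), constant current ca. 3 mA cm−2, 2.0–2.2 F per mol of 3; 9 (1.3 equiv), TEMPO (20 mol %), 2,6-lutidine (0.5 equiv), nBu4NPF6 (0.1 M), MeCN/HFIP 9:1, 0 °C → rt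
Reagents that add atoms: none
Why: Proposed new method: anodically generated oxoammonium (TEMPO+, about +0.7 V vs SCE, well below the potentials of the three trisubstituted alkenes) is attacked at oxygen by C6 of the lutidinium enolate of 9 to give alkoxyamine 10, which loses TEMPO–H across C6–CH3 to the exocyclic methylene trione 11 (a quinone-methide-type Michael acceptor), while TEMPO–H is re-oxidised at the anode and protons are reduced to H2 at the cathode. The only unsubstituted ring carbon of 3 (C5, flanked by two OH groups) then adds to the CH2 terminus of 11 in a Friedel–Crafts/Michael step and tautomerisation (re-aromatisation of the arene, re-enolisation of the trione) gives 12, so the CH2–aryl bond is formed as a net C(sp3)–H/C(sp2)–H dehydrogenative coupling. The closest known reaction types are the TEMPO/Ag2O dehydrogenation of C6-methyl dearomatised acylphloroglucinols to this kind of methylene trione with capture in the flask, the Mannich-base alkylation of acylphloroglucinols by such acceptors, and TEMPO-mediated anodic dehydrogenations; what is new is driving the sequence at an electrode with an arene as the trap. No ring is closed and no stereocentre is created in 12 (the C6 centre of 10 is transient), and the quaternary C4 has no α-hydrogen and keeps its configuration. The step needs chemoselective oxidation of the C6-methyl enol in the presence of phenol 3, product 12 and the alkenes, which the low mediator potential, the much higher acidity of the β-triketone (essentially only 9 is ionised by 2,6-lutidine) and the charge limit of about 2 F per mol are meant to secure. It also needs cross- over homo-coupling and C- over O-alkylation, which follow from the substitution pattern (9 has no free nucleophilic ring CH, 3 has exactly one, no formaldehyde equivalent is present) and from reversible O-addition against irreversible re-aromatising C-addition.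

**Compound list**

1 | phloroglucinol (benzene-1,3,5-triol) | Oc1cc(O)cc(O)c1 | starting material
2 | 1-(2,4,6-trihydroxyphenyl)butan-1-one | CCCC(=O)c1c(O)cc(O)cc1O | intermediate
3 | 1-[2,4,6-trihydroxy-3-(3-methylbut-2-en-1-yl)phenyl]butan-1-one | CCCC(=O)c1c(O)c(CC=C(C)C)c(O)cc1O | intermediate
4 | 1-(2,4,6-trihydroxyphenyl)ethan-1-one (phloroacetophenone) | CC(=O)c1c(O)cc(O)cc1O | starting material
5 | 1-(2,4,6-trihydroxy-3-methylphenyl)ethan-1-one (3-methylphloroacetophenone) | CC(=O)c1c(O)cc(O)c(C)c1O | intermediate (not isolated)
6 | 1-(2,4,6-trihydroxy-3,5-dimethylphenyl)ethan-1-one | CC(=O)c1c(O)c(C)c(O)c(C)c1O | intermediate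
7 | geraniol, (2E)-3,7-dimethylocta-2,6-dien-1-ol | OC/C=C(\C)CCC=C(C)C | starting material
8 | (2E)-3,7-dimethylocta-2,6-dien-1-yl methyl carbonate | COC(=O)OC/C=C(\C)CCC=C(C)C | intermediate
9 | (4R)-2-acetyl-4-[(2E)-3,7-dimethylocta-2,6-dien-1-yl]-3,5-dihydroxy-4,6-dimethylcyclohexa-2,5-dien-1-one | CC1=C(O)[C@@](C)(C/C=C(\C)CCC=C(C)C)C(O)=C(C(C)=O)C1=O | intermediate
10 | (4S)-2-acetyl-4-[(2E)-3,7-dimethylocta-2,6-dien-1-yl]-3-hydroxy-4,6-dimethyl-6-[(2,2,6,6-tetramethylpiperidin-1-yl)oxy]cyclohex-2-ene-1,5-dione, both C6 epimers (the letter at C4 changes by CIP ranking only, the spatial arrangement is that of 9) | CC1(ON2C(C)(C)CCCC2(C)C)C(=O)[C@@](C)(C/C=C(\C)CCC=C(C)C)C(O)=C(C(C)=O)C1=O | intermediate (not isolated)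
11 | (4S)-2-acetyl-4-[(2E)-3,7-dimethylocta-2,6-dien-1-yl]-3-hydroxy-4-methyl-6-methylidenecyclohex-2-ene-1,5-dione (same spatial arrangement at C4 as 9) | C=C1C(=O)[C@@](C)(C/C=C(\C)CCC=C(C)C)C(O)=C(C(C)=O)C1=O | intermediate (not isolated)
12 | (4R)-2-acetyl-6-{[3-butanoyl-2,4,6-trihydroxy-5-(3-methylbut-2-en-1-yl)phenyl]methyl}-4-[(2E)-3,7-dimethylocta-2,6-dien-1-yl]-3,5-dihydroxy-4-methylcyclohexa-2,5-dien-1-one | CCCC(=O)c1c(O)c(CC=C(C)C)c(O)c(CC2=C(O)[C@@](C)(C/C=C(\C)CCC=C(C)C)C(O)=C(C(C)=O)C2=O)c1O | target

**Step count**

Total steps: 6. Longest linear sequence: 3 steps (4 → 6 → 9 → 12, or 1 → 2 → 3 → 12).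

**Steps most likely to fail**

1. Step 6 (Proposed new method). The oxoammonium mediator may oxidise the phenol partner or the coupled product further, may attack the trisubstituted alkenes in an ene-type reaction, or the methylene trione may oligomerise before it is captured. Fallback with known chemistry, taking the oxidation out of the coupling: starting from 9, chemical dehydrogenation with TEMPO/Ag2O (the known reagent pair for C6-methyl compounds of this class) is run in toluene at rt in the presence of morpholine, which adds to the methylene trione and should give the isolable Mannich base (4R)-2-acetyl-4-[(2E)-3,7-dimethylocta-2,6-dien-1-yl]-3,5-dihydroxy-4-methyl-6-(morpholin-4-ylmethyl)cyclohexa-2,5-dien-1-one F1. Heating F1 with 3 and NaOAc in dioxane at 90 °C (amine elimination, then Michael addition of the arene, the classical Mannich-base route to unsymmetrical methylene-bridged phloroglucinols) should return the route at 12, with no oxidant ever in contact with 3 or 12.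

2. Step 5. The catalyst may discriminate poorly between the two enantiotopic faces of the reacting ring carbon, the π-allyl may scramble E/Z, or a second geranylation may occur at C6. Fallback replacing asymmetric catalysis by resolution: starting from 6, base-mediated dearomative C-alkylation with geranyl bromide (NaOMe, MeOH, 0 °C → rt; the E-alkene is untouched in an SN2 reaction) should give racemic 2-acetyl-4-[(2E)-3,7-dimethylocta-2,6-dien-1-yl]-3,5-dihydroxy-4,6-dimethylcyclohexa-2,5-dien-1-one F2. The enantiomers are then separated by preparative SFC on an amylose-based chiral stationary phase, the (R)-enantiomer being assigned by ECD against calculation, which returns the route at 9.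

3. Step 2. Statistical over-prenylation (second C-prenylation, gem-diprenylation with dearomatisation), O-prenylation, and acid-induced chroman closure on work-up may erode the mono-C-prenyl product. Fallback by a directed para-Claisen sequence: starting from 2, MOMCl/iPr2NEt (CH2Cl2, 0 °C) protects all but the chelated hydroxyl to give 1-[2-hydroxy-4,6-bis(methoxymethoxy)phenyl]butan-1-one F3. O-Prenylation (prenyl bromide, K2CO3, DMF, rt) gives 1-{2,4-bis(methoxymethoxy)-6-[(3-methylbut-2-en-1-yl)oxy]phenyl}butan-1-one F4. Heating in N,N-diethylaniline at about 200 °C (Claisen then Cope, net para migration with the prenyl group un-inverted) gives 1-[6-hydroxy-2,4-bis(methoxymethoxy)-3-(3-methylbut-2-en-1-yl)phenyl]butan-1-one F5. Removal of both MOM groups with HCl in MeOH at rt returns the route at 3.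

**Further compounds**

F1 | step 6 | (4R)-2-acetyl-4-[(2E)-3,7-dimethylocta-2,6-dien-1-yl]-3,5-dihydroxy-4-methyl-6-(morpholin-4-ylmethyl)cyclohexa-2,5-dien-1-one | O1CCN(CC1)CC2=C(O)[C@@](C)(C/C=C(\C)CCC=C(C)C)C(O)=C(C(C)=O)C2=O
F2 | step 5 | racemic 2-acetyl-4-[(2E)-3,7-dimethylocta-2,6-dien-1-yl]-3,5-dihydroxy-4,6-dimethylcyclohexa-2,5-dien-1-one | CC1=C(O)C(C)(C/C=C(\C)CCC=C(C)C)C(O)=C(C(C)=O)C1=O
F3 | step 2 | 1-[2-hydroxy-4,6-bis(methoxymethoxy)phenyl]butan-1-one | CCCC(=O)c1c(O)cc(OCOC)cc1OCOC
F4 | step 2 | 1-{2,4-bis(methoxymethoxy)-6-[(3-methylbut-2-en-1-yl)oxy]phenyl}butan-1-one | CCCC(=O)c1c(OCC=C(C)C)cc(OCOC)cc1OCOC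
F5 | step 2 | 1-[6-hydroxy-2,4-bis(methoxymethoxy)-3-(3-methylbut-2-en-1-yl)phenyl]butan-1-one | CCCC(=O)c1c(O)cc(OCOC)c(CC=C(C)C)c1OCOC
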